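J.D grows at kJ[J][D], where kJ is the constant of J + D; we want that growth and the level of J at the end of this flask.

E 20 mM; D 4.00 equiv; time 2.0 h

    J ⇌ Q, settled at all times (K1 = 2.1)
    J + D → J.D (k2 = 12.6 L mol⁻¹ h⁻¹)
    D + Q → D.Q (k3 = 5.71 L mol⁻¹ h⁻¹)
    E ⇌ J, rate k4*(cs4 - [J]) while solid is left; crystals form when [J] > cs4 (cs4 = 19 mM, k4 = 0.200 h⁻¹)

* J.D at 2.0 h, in percent of the E charged
* concentration of J in solution at 2.0 h, in percent of saturation

- given per volume of solution although it is solid: E
- at the start none of E is in solution
- J means what is dissolved; the solid is not counted in it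
- run time (flask): 2.0 h

D stands at 80.0 mM. We hold it constant for now, which makes the step pseudo-first-order, and the question becomes what [J] is.

First guess: J stands at its solubility 19 mM. But J.D would then form at 19.2 mM h⁻¹, faster than the 3.80 mM h⁻¹ that is the most dissolution can supply. So J stays low.

Second guess: inflow equals kJ[D][J], giving J = 3.77 mM. But Q stands at K times J, with K the balance constant, so inflow fills the pool J + Q, and D drains Q too, with constant kQ. The drain constant λ is the first-order constant at which D empties that pool:

λ = [D](kJ + K·kQ)/(1 + K) = 0.635 h⁻¹

Dissolution slows as J rises, which adds its coefficient k, shared over the pool, and gives a, the constant at which the pool approaches its level: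

a = λ + k/(1 + K) = 0.699 h⁻¹

While solid lasts and [D] holds, this reckoning puts the level of J at 1.75 mM. Another doubt: the lifetime 1/a, 1.43 h, is not much shorter than the run, so we reckon J as still approaching that level:

J = 1.32 mM, or 6.95% of saturation

J.D = kJ[D]∫J dt, or 8.16% of E

The constant [D] remains open to doubt: the reckoning spends 3.98% of it. We let that stand. Solid stays through the run, since step 4 can deliver at most 38.0% of the E charged by 2.0 h.

The forecast gave J.D at 7.9% of the E charged (7.4% to 8.4%) and J at 7.1% of saturation (6.6% to 7.6%), with J “still approaching a quasi-steady level”. Our J.D stands higher.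

The flask gives J.D at 8.03% of the E charged and J at 7.03% of saturation.

It ends with 96% of its D, at which λ comes to 0.610 h⁻¹. In the neighbouring flask with 16.0 equiv of D, λ grows with [D] to 2.54 h⁻¹ and a to 2.60 h⁻¹. The lifetime falls to 0.385 h, well inside the run. We reckon J at 0.468 mM, or 2.34% of E, and J.D at 15.4%. That flask gives J 2.37% and J.D 15.3%.

(The constants used here were set for the occasion; no experiment stands behind them.)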